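**Plan**

Numbering and cuts: ring C15–C1–C2–C3–C4, enal arm C5=C6(CH3)–C7HO on C4, chain C14–C13(CH3)–C12=C11–C10(CH3)2–C9(=O)–C8 on C15. The retrosynthesis removes the three esters, cuts C11=C12 (cross-metathesis), takes the enal back to a C5 carbinol and cuts C4–C5 (aldol with methacrolein), cuts C2–CH3, excises C2 (bonds C1–C2 and C2–C3), splits the cyclobutanone into dichloroketene and an enol ether (bonds C15–C4 and C1–C3), and last cuts C13–C14 (crotylboration).
Enabling feature: C15 is a quaternary ring carbon bearing O15 and the oxygenated C14, so O14 and O15 can share one dioxolane carrying an exocyclic C15=C1 enol ether. A ketene adds across it at C15, and the spiro cyclobutanone supplies C3 as carbonyl and C4 as CCl2, the two ring carbons that later carry the benzoate and the enal arm.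
Forward order: chain C13–C14–C15–C1 from glyceraldehyde and a crotylboronate; four-membered ring C15–C1–C3–C4 by [2+2]; five-membered ring by insertion of C2; then C4 arm, C2 methyl, C3 alcohol and benzoate, enal, C8–C11 chain end, diol release, acetates.
Stereochemistry: C13/C14 from (E)-crotylboration of (S)-glyceraldehyde acetonide (whose own centre is then erased and rebuilt); C15 from ketene addition anti to the C14 substituent of the dioxolane; C4 from aldol addition on the O15 face; C2 from methylation trans to the C4 arm; C3 from hydride attack anti to that arm; both alkenes arise E (allylic transposition, metathesis).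

Key step: step 8

Assumption: the aldol carbinol C5 in 18–24 is drawn as the anti epimer expected from a chair transition state; this centre is erased in step 16, so either epimer can be carried forward.
Assumption: 1, 2, 9, 11, 16 and 27 are bought; 1 is distilled just before use.

**Route**

Step 1
Reactants: 1 (S)-2,3-O-isopropylideneglyceraldehyde; 2 (E)-crotylboronic acid pinacol ester
Product: 4 (1R,2R)-1-[(4S)-2,2-dimethyl-1,3-dioxolan-4-yl]-2-methylbut-3-en-1-ol, via pinacol borate ester 3 (not isolated)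
Conditions: CH2Cl2, 23 °C, 48 h; then aq. NaHCO3
Reagents that add atoms: none
Why: Aldehyde crotylboration through a closed six-membered chair transition state should turn the E geometry of 2 into the anti C13/C14 relationship, attack anti to the α-oxygen of 1 (non-chelation control) should favour the 14,15-anti adduct, and hydrolysis of borate 3 on work-up frees the alcohol.

Step 2
Reactants: 4 crotyl adduct (terminal acetonide)
Product: 5 (2S,3R,4R)-4-methylhex-5-ene-1,2,3-triol
Conditions: AcOH/H2O (4:1), 40 °C; toluene azeotrope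
Reagents that add atoms: none
Why: Acid-catalysed acetal hydrolysis is needed because equilibration to the internal O14/O15 acetonide (a cis-dioxolane) is not favoured, and it touches no stereocentre.

Step 3
Reactants: 5 triol
Product: 6 (2R,3R,4R)-1-iodo-4-methylhex-5-ene-2,3-diol
Conditions: PPh3, imidazole, I2 (added last, in portions), THF, 0 °C
Reagents that add atoms: iodine, SMILES II
Why: In this Appel-type (Garegg–Samuelsson) iodination the alkoxyphosphonium ion is displaced by iodide only at the unhindered primary carbon C1, and keeping free iodine low should avoid iodoetherification of the alkene.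

Step 4
Reactants: 6 iodo diol
Product: 7 (4R,5R)-4-[(2R)-but-3-en-2-yl]-5-(iodomethyl)-2,2-dimethyl-1,3-dioxolane
Conditions: 2,2-dimethoxypropane, PPTS (cat.), CH2Cl2, 23 °C
Reagents that add atoms: 2,2-dimethoxypropane, SMILES COC(C)(C)OC
Why: Acid-catalysed transketalisation ties the only remaining 1,2-diol (O14/O15) into the cis-4,5-disubstituted dioxolane, so that steps 2–4 together move the acetonide from O15/O1 to O14/O15.

Step 5
Reactants: 7 iodomethyl dioxolane
Product: 8 (4R)-4-[(2R)-but-3-en-2-yl]-2,2-dimethyl-5-methylidene-1,3-dioxolane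
Conditions: t-BuOK, THF, 0 → 23 °C; crude product kept over K2CO3
Reagents that add atoms: none
Why: E2 dehydroiodination is the usual entry to 4-methylidene-1,3-dioxolanes, and since the only β-hydrogen sits on C15 the exocyclic enol ether C15=C1 must form, erasing on purpose the centre that steered step 1.

Step 6
Reactants: 8 exocyclic enol ether; 9 trichloroacetyl chloride
Product: 10 (4S,8R)-8-[(2R)-but-3-en-2-yl]-1,1-dichloro-6,6-dimethyl-5,7-dioxaspiro[3.4]octan-2-one
Conditions: Zn(Cu) couple, Et2O/DME, 0 → 23 °C, slow addition of 9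
Reagents that add atoms: none
Why: In this ketene–alkene [2+2] cycloaddition, dichloroketene made in the flask by zinc dechlorination should add to the electron-rich enol ether in preference to the vinyl group, its carbonyl carbon bonding to the nucleophilic CH2 (C1) and its CCl2 carbon to C15 from the dioxolane face anti to the but-3-en-2-yl group on C14, which sets C15.

Step 7
Reactants: 11 N-methyl-N-nitroso-p-toluenesulfonamide
Product: 12 diazomethane (dry solution in Et2O)
Conditions: KOH, H2O/EtOH, Et2O, 65 °C, co-distillation into Et2O at 0 °C (smooth-joint glassware, blast shield)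
Reagents that add atoms: none
Why: Base-induced cleavage of the N-nitrososulfonamide (hydroxide attack at sulfur, then loss of hydroxide from the methyldiazotate) is the standard laboratory source of diazomethane, which is distilled with ether and used at once.

Step 8
Reactants: 10 spiro dichlorocyclobutanone; 12 diazomethane
Product: 14 (4R,5S)-4-[(2R)-but-3-en-2-yl]-6,6-dichloro-2,2-dimethyl-1,3-dioxaspiro[4.4]nonan-7-one, via diazonium betaine 13 (not isolated)
Conditions: 12 (ca. 2.5 equiv) in Et2O, MeOH (cat.), 0 → 23 °C; AcOH quench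
Reagents that add atoms: none
Why: Diazomethane adds through carbon to the strained, chlorine-activated carbonyl C3 to give betaine 13, and loss of N2 is coupled to a 1,2-shift of the ring CH2 (C1) from C3 to the new carbon C2, so that bonds C1–C2 and C2–C3 are present in 14. The closest known reaction type is the diazomethane homologation of α,α-dichlorocyclobutanones to α,α-dichlorocyclopentanones, a Tiffeneau–Demjanov-type ring enlargement. The five-membered ring is therefore not closed by a cyclisation but arises by one-carbon expansion of the four-membered ring made in step 6, driven by release of ring strain. No stereocentre is formed, because the migrating carbon is a CH2 group and the spiro centre C15 set in step 6 is a spectator. The selectivity needed is migration of C1 instead of C4, and the two chlorines secure it because the electron-poor CCl2 carbon is the poorer migrating group. A second homologation should be slow once the strain is gone, and the vinyl group and the acetonide do not react with diazomethane under these conditions.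

Step 9
Reactants: 14 dichlorocyclopentanone
Product: 15 (4R,5S)-4-[(2R)-but-3-en-2-yl]-6-chloro-2,2-dimethyl-1,3-dioxaspiro[4.4]nonan-7-one (mixture of C6 epimers)
Conditions: Bu3SnH (1.05 equiv), AIBN (cat.), benzene, 80 °C
Reagents that add atoms: none
Why: In this radical-chain hydrodechlorination, chlorine abstraction from CCl2 is much faster than from the CHCl product, so one equivalent removes one chlorine, and because a C4 radical and not an enolate is the intermediate the β-oxygen O15 is not expelled (5-exo closure onto the vinyl group would need a trans-fused bicycle); the C4 epimers converge in step 10.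

Step 10
Reactants: 15 α-chloro ketone; 16 methacrolein (2-methylprop-2-enal)
Product: 18 (4R,5R,6R)-4-[(2R)-but-3-en-2-yl]-6-[(1R)-1-hydroxy-2-methylprop-2-en-1-yl]-2,2-dimethyl-1,3-dioxaspiro[4.4]nonan-7-one, via samarium enolate 17 (not isolated)
Conditions: 15 and 16 (3 equiv), THF, −78 °C; SmI2 (2.1 equiv, 0.1 M in THF) added dropwise; aq. NH4Cl at −78 °C
Reagents that add atoms: none
Why: In this samarium Reformatsky-type aldol, two-electron reduction of the C–Cl bond at −78 °C gives enolate 17 regiospecifically at C3/C4, capture by the aldehyde through a chair transition state should outrun β-elimination of O15, and the aldehyde should enter on the face of the small, samarium-coordinating O15 and anti to C14, which sets C4 with C5 cis to O15 and gives the anti C4/C5 pair.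

Step 11
Reactants: 18 aldol
Product: 19 (4R,5R,6R)-4-[(2R)-but-3-en-2-yl]-2,2-dimethyl-6-[(1R)-2-methyl-1-(triethylsilyloxy)prop-2-en-1-yl]-1,3-dioxaspiro[4.4]nonan-7-one
Conditions: Et3SiOTf, 2,6-lutidine, CH2Cl2, −78 °C
Reagents that add atoms: triethylsilyl trifluoromethanesulfonate, SMILES CC[Si](CC)(CC)OS(=O)(=O)C(F)(F)F
Why: Silyl triflate silylation at low temperature caps the aldol hydroxyl before retro-aldol or dehydration can set in and makes the C4 arm the largest group on the ring, which steps 12 and 13 rely on.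

Step 12
Reactants: 19 silyl-protected ketone
Product: 21 (4R,5R,6R,8R)-4-[(2R)-but-3-en-2-yl]-2,2,8-trimethyl-6-[(1R)-2-methyl-1-(triethylsilyloxy)prop-2-en-1-yl]-1,3-dioxaspiro[4.4]nonan-7-one, via lithium enolate 20 (not isolated)
Conditions: LiN(i-Pr)2 (1.1 equiv), THF, −78 °C; MeI (5 equiv), DMPU, −78 → −40 °C
Reagents that add atoms: iodomethane, SMILES CI
Why: In this kinetic enolate alkylation, deprotonation should occur at the open C2 methylene and not at the shielded C4 methine (so neither O15 nor the silyloxy group is expelled), and SN2 methylation of enolate 20 anti to the pseudoaxial C4 arm should place the methyl group trans to it, which sets C2.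

Step 13
Reactants: 21 2-methyl ketone
Product: 22 (4R,5R,6R,7S,8R)-4-[(2R)-but-3-en-2-yl]-2,2,8-trimethyl-6-[(1R)-2-methyl-1-(triethylsilyloxy)prop-2-en-1-yl]-1,3-dioxaspiro[4.4]nonan-7-ol
Conditions: LiBH(s-Bu)3 (L-Selectride), THF, −78 °C; then H2O
Reagents that add atoms: none
Why: In this 1,2-reduction under steric approach control, the bulky trialkylborohydride should attack C3 from the face of the small C2 methyl group, anti to the large silyloxyalkyl arm on C4 and to O15, so that the new hydroxyl is cis to the arm and trans to the methyl group.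

Step 14
Reactants: 22 secondary alcohol
Product: 23 (4R,5R,6R,7S,8R)-4-[(2R)-but-3-en-2-yl]-2,2,8-trimethyl-6-[(1R)-2-methyl-1-(triethylsilyloxy)prop-2-en-1-yl]-1,3-dioxaspiro[4.4]nonan-7-yl benzoate
Conditions: BzCl, DMAP, pyridine, CH2Cl2, 23 → 40 °C
Reagents that add atoms: benzoyl chloride, SMILES ClC(=O)c1ccccc1
Why: DMAP-catalysed acylation through the N-benzoylpyridinium ion should esterify the hindered secondary alcohol with retention, since the C–O bond is not touched.

Step 15
Reactants: 23 benzoate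
Product: 24 (4R,5R,6S,7S,8R)-4-[(2R)-but-3-en-2-yl]-6-[(1R)-1-hydroxy-2-methylprop-2-en-1-yl]-2,2,8-trimethyl-1,3-dioxaspiro[4.4]nonan-7-yl benzoate
Conditions: HF·pyridine, pyridine, THF, 0 → 23 °C
Reagents that add atoms: none
Why: Fluoride-driven Si–O cleavage in a buffered medium should remove the triethylsilyl group while the acetonide stays and the benzoate does not migrate.

Step 16
Reactants: 24 secondary allylic alcohol
Product: 25 (4R,5R,6S,7S,8R)-4-[(2R)-but-3-en-2-yl]-6-[(1E)-3-hydroxy-2-methylprop-1-en-1-yl]-2,2,8-trimethyl-1,3-dioxaspiro[4.4]nonan-7-yl benzoate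
Conditions: Ph3SiOReO3 (5 mol %), Et2O, 0 °C
Reagents that add atoms: none
Why: The rhenium-oxo-catalysed 1,3-transposition of an allylic alcohol ([3,3] shift of the perrhenate ester) should run towards the primary alcohol with the trisubstituted alkene, and the chair transition state with the ring carbon C4 equatorial gives the E alkene while erasing C5.

Step 17
Reactants: 25 primary allylic alcohol
Product: 26 (4R,5R,6S,7S,8R)-4-[(2R)-but-3-en-2-yl]-2,2,8-trimethyl-6-[(1E)-2-methyl-3-oxoprop-1-en-1-yl]-1,3-dioxaspiro[4.4]nonan-7-yl benzoate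
Conditions: activated MnO2 (20 equiv), CH2Cl2, 23 °C
Reagents that add atoms: none
Why: Allylic oxidation on MnO2 is neutral and selective for the allylic alcohol, so the E enal should form without epimerisation at C4 or loss of benzoate.

Step 18
Reactants: 27 2,2-dimethylbut-3-enoic acid
Product: 30 3,3-dimethylpent-4-en-2-one, via lithium carboxylate 28 (not isolated), via dilithium gem-diolate 29 (not isolated)
Conditions: MeLi (2.2 equiv), Et2O, 0 → 23 °C; inverse quench into cold 1 M HCl
Reagents that add atoms: methyllithium, SMILES [Li]C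
Why: Addition of methyllithium to a lithium carboxylate stops at the gem-diolate 29, which collapses to the methyl ketone only on work-up, and the quaternary α-carbon rules out enolisation.

Step 19
Reactants: 26 enal with terminal vinyl group; 30 3,3-dimethylpent-4-en-2-one
Product: 31 (4R,5R,6S,7S,8R)-4-[(2R,3E)-5,5-dimethyl-6-oxohept-3-en-2-yl]-2,2,8-trimethyl-6-[(1E)-2-methyl-3-oxoprop-1-en-1-yl]-1,3-dioxaspiro[4.4]nonan-7-yl benzoate
Conditions: Hoveyda–Grubbs second-generation catalyst RuCl2(H2IMes)(=CH-C6H4-2-O-i-Pr) (10 mol %, two portions), 30 (6 equiv), CH2Cl2, 40 °C, argon sparge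
Reagents that add atoms: none
Why: In this olefin cross-metathesis the partner 30 carries its vinyl group on a quaternary carbon and cannot homodimerise, so an excess of this volatile ketone should drive selective cross-coupling with the α-branched vinyl group, the two bulky substituents enforce the E alkene, and the electron-poor trisubstituted enal is expected to stay out of the reaction.

Step 20
Reactants: 31 acetonide
Product: 32 (1S,2S,3R,5R)-3-hydroxy-3-[(1R,2R,3E)-1-hydroxy-2,5,5-trimethyl-6-oxohept-3-en-1-yl]-5-methyl-2-[(1E)-2-methyl-3-oxoprop-1-en-1-yl]cyclopentyl benzoate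
Conditions: CF3CO2H/H2O (9:1), CH2Cl2, 0 °C
Reagents that add atoms: none
Why: Acid-catalysed acetal hydrolysis frees the C14/C15 diol, and the benzoate, the enal and the β,γ-unsaturated ketone (C10 is quaternary, so it cannot move into conjugation) should tolerate the brief acid treatment.

Step 21
Reactants: 32 diol
Product: 33 (1S,2S,3R,5R)-3-acetoxy-3-[(1R,2R,3E)-1-acetoxy-2,5,5-trimethyl-6-oxohept-3-en-1-yl]-5-methyl-2-[(1E)-2-methyl-3-oxoprop-1-en-1-yl]cyclopentyl benzoate (CNP0489076.2)
Conditions: Ac2O (10 equiv), DMAP (2 equiv), Et3N, CH2Cl2, 40 °C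
Reagents that add atoms: acetic anhydride, SMILES CC(=O)OC(C)=O
Why: DMAP-catalysed acylation should acetylate the secondary C14 hydroxyl quickly and, with excess reagent and gentle heating, the tertiary C15 hydroxyl as well, in a basic medium that leaves the enal and the methyl ketone alone.

**Compound list**

1 | (S)-2,3-O-isopropylideneglyceraldehyde [(4S)-2,2-dimethyl-1,3-dioxolane-4-carbaldehyde] | O=C[C@@H]1COC(C)(C)O1 | starting material
2 | (E)-crotylboronic acid pinacol ester [2-[(2E)-but-2-en-1-yl]-4,4,5,5-tetramethyl-1,3,2-dioxaborolane] | C/C=C/CB1OC(C)(C)C(C)(C)O1 | starting material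
3 | pinacol borate ester of 4 [2-{[(1R,2R)-1-[(4S)-2,2-dimethyl-1,3-dioxolan-4-yl]-2-methylbut-3-en-1-yl]oxy}-4,4,5,5-tetramethyl-1,3,2-dioxaborolane] | O([C@H]([C@H](C)C=C)[C@@H]1COC(C)(C)O1)B1OC(C)(C)C(C)(C)O1 | intermediate
4 | (1R,2R)-1-[(4S)-2,2-dimethyl-1,3-dioxolan-4-yl]-2-methylbut-3-en-1-ol | O[C@H]([C@H](C)C=C)[C@@H]1COC(C)(C)O1 | intermediate
5 | (2S,3R,4R)-4-methylhex-5-ene-1,2,3-triol | O[C@H]([C@H](C)C=C)[C@@H](O)CO | intermediate
6 | (2R,3R,4R)-1-iodo-4-methylhex-5-ene-2,3-diol | O[C@H]([C@H](C)C=C)[C@@H](O)CI | intermediate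
7 | (4R,5R)-4-[(2R)-but-3-en-2-yl]-5-(iodomethyl)-2,2-dimethyl-1,3-dioxolane (cis) | O1[C@H]([C@H](C)C=C)[C@@H](OC1(C)C)CI | intermediate
8 | (4R)-4-[(2R)-but-3-en-2-yl]-2,2-dimethyl-5-methylidene-1,3-dioxolane | O1[C@H]([C@H](C)C=C)C(=C)OC1(C)C | intermediate
9 | trichloroacetyl chloride | ClC(=O)C(Cl)(Cl)Cl | starting material
10 | (4S,8R)-8-[(2R)-but-3-en-2-yl]-1,1-dichloro-6,6-dimethyl-5,7-dioxaspiro[3.4]octan-2-one | O1[C@H]([C@H](C)C=C)[C@@]2(OC1(C)C)CC(=O)C2(Cl)Cl | intermediate
11 | N-methyl-N-nitroso-p-toluenesulfonamide | Cc1ccc(cc1)S(=O)(=O)N(C)N=O | starting material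
12 | diazomethane | C=[N+]=[N-] | intermediate
13 | diazonium betaine from 10 and 12 (C3 alkoxide bearing CH2–N2+; C3 configuration undefined) | O1[C@H]([C@H](C)C=C)[C@@]2(OC1(C)C)CC([O-])(C[N+]#N)C2(Cl)Cl | intermediate
14 | (4R,5S)-4-[(2R)-but-3-en-2-yl]-6,6-dichloro-2,2-dimethyl-1,3-dioxaspiro[4.4]nonan-7-one | O1[C@H]([C@H](C)C=C)[C@@]2(OC1(C)C)CCC(=O)C2(Cl)Cl | intermediate
15 | (4R,5S)-4-[(2R)-but-3-en-2-yl]-6-chloro-2,2-dimethyl-1,3-dioxaspiro[4.4]nonan-7-one (C6 epimers) | O1[C@H]([C@H](C)C=C)[C@@]2(OC1(C)C)CCC(=O)C2Cl | intermediate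
16 | methacrolein (2-methylprop-2-enal) | CC(=C)C=O | starting material
17 | diiodosamarium enolate of 15 (C3=C4–O–SmI2, trivalent samarium) | O1[C@H]([C@H](C)C=C)[C@@]2(OC1(C)C)CCC(O[Sm](I)I)=C2 | intermediate
18 | (4R,5R,6R)-4-[(2R)-but-3-en-2-yl]-6-[(1R)-1-hydroxy-2-methylprop-2-en-1-yl]-2,2-dimethyl-1,3-dioxaspiro[4.4]nonan-7-one | O1[C@H]([C@H](C)C=C)[C@@]2(OC1(C)C)CCC(=O)[C@@H]2[C@@H](O)C(C)=C | intermediate
19 | (4R,5R,6R)-4-[(2R)-but-3-en-2-yl]-2,2-dimethyl-6-[(1R)-2-methyl-1-(triethylsilyloxy)prop-2-en-1-yl]-1,3-dioxaspiro[4.4]nonan-7-one | O1[C@H]([C@H](C)C=C)[C@@]2(OC1(C)C)CCC(=O)[C@@H]2[C@@H](O[Si](CC)(CC)CC)C(C)=C | intermediate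
20 | lithium enolate of 19 (C2=C3–OLi) | O1[C@H]([C@H](C)C=C)[C@@]2(OC1(C)C)CC=C(O[Li])[C@@H]2[C@@H](O[Si](CC)(CC)CC)C(C)=C | intermediate
21 | (4R,5R,6R,8R)-4-[(2R)-but-3-en-2-yl]-2,2,8-trimethyl-6-[(1R)-2-methyl-1-(triethylsilyloxy)prop-2-en-1-yl]-1,3-dioxaspiro[4.4]nonan-7-one | O1[C@H]([C@H](C)C=C)[C@@]2(OC1(C)C)C[C@@H](C)C(=O)[C@@H]2[C@@H](O[Si](CC)(CC)CC)C(C)=C | intermediate
22 | (4R,5R,6R,7S,8R)-4-[(2R)-but-3-en-2-yl]-2,2,8-trimethyl-6-[(1R)-2-methyl-1-(triethylsilyloxy)prop-2-en-1-yl]-1,3-dioxaspiro[4.4]nonan-7-ol | O1[C@H]([C@H](C)C=C)[C@@]2(OC1(C)C)C[C@@H](C)[C@H](O)[C@@H]2[C@@H](O[Si](CC)(CC)CC)C(C)=C | intermediate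
23 | (4R,5R,6R,7S,8R)-4-[(2R)-but-3-en-2-yl]-2,2,8-trimethyl-6-[(1R)-2-methyl-1-(triethylsilyloxy)prop-2-en-1-yl]-1,3-dioxaspiro[4.4]nonan-7-yl benzoate | O1[C@H]([C@H](C)C=C)[C@@]2(OC1(C)C)C[C@@H](C)[C@H](OC(=O)c3ccccc3)[C@@H]2[C@@H](O[Si](CC)(CC)CC)C(C)=C | intermediate
24 | (4R,5R,6S,7S,8R)-4-[(2R)-but-3-en-2-yl]-6-[(1R)-1-hydroxy-2-methylprop-2-en-1-yl]-2,2,8-trimethyl-1,3-dioxaspiro[4.4]nonan-7-yl benzoate | O1[C@H]([C@H](C)C=C)[C@@]2(OC1(C)C)C[C@@H](C)[C@H](OC(=O)c3ccccc3)[C@@H]2[C@@H](O)C(C)=C | intermediate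
25 | (4R,5R,6S,7S,8R)-4-[(2R)-but-3-en-2-yl]-6-[(1E)-3-hydroxy-2-methylprop-1-en-1-yl]-2,2,8-trimethyl-1,3-dioxaspiro[4.4]nonan-7-yl benzoate | O1[C@H]([C@H](C)C=C)[C@@]2(OC1(C)C)C[C@@H](C)[C@H](OC(=O)c3ccccc3)[C@@H]2/C=C(\C)CO | intermediate
26 | (4R,5R,6S,7S,8R)-4-[(2R)-but-3-en-2-yl]-2,2,8-trimethyl-6-[(1E)-2-methyl-3-oxoprop-1-en-1-yl]-1,3-dioxaspiro[4.4]nonan-7-yl benzoate | O1[C@H]([C@H](C)C=C)[C@@]2(OC1(C)C)C[C@@H](C)[C@H](OC(=O)c3ccccc3)[C@@H]2/C=C(\C)C=O | intermediate
27 | 2,2-dimethylbut-3-enoic acid | C=CC(C)(C)C(=O)O | starting material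
28 | lithium 2,2-dimethylbut-3-enoate | C=CC(C)(C)C(=O)O[Li] | intermediate
29 | dilithium 3,3-dimethylpent-4-ene-2,2-diolate | C=CC(C)(C)C(C)(O[Li])O[Li] | intermediate
30 | 3,3-dimethylpent-4-en-2-one | C=CC(C)(C)C(C)=O | intermediate
31 | (4R,5R,6S,7S,8R)-4-[(2R,3E)-5,5-dimethyl-6-oxohept-3-en-2-yl]-2,2,8-trimethyl-6-[(1E)-2-methyl-3-oxoprop-1-en-1-yl]-1,3-dioxaspiro[4.4]nonan-7-yl benzoate | O1[C@H]([C@H](C)/C=C/C(C)(C)C(C)=O)[C@@]2(OC1(C)C)C[C@@H](C)[C@H](OC(=O)c3ccccc3)[C@@H]2/C=C(\C)C=O | intermediate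
32 | (1S,2S,3R,5R)-3-hydroxy-3-[(1R,2R,3E)-1-hydroxy-2,5,5-trimethyl-6-oxohept-3-en-1-yl]-5-methyl-2-[(1E)-2-methyl-3-oxoprop-1-en-1-yl]cyclopentyl benzoate | O[C@H]([C@H](C)/C=C/C(C)(C)C(C)=O)[C@@]1(O)C[C@@H](C)[C@H](OC(=O)c2ccccc2)[C@@H]1/C=C(\C)C=O | intermediate
33 | (1S,2S,3R,5R)-3-acetoxy-3-[(1R,2R,3E)-1-acetoxy-2,5,5-trimethyl-6-oxohept-3-en-1-yl]-5-methyl-2-[(1E)-2-methyl-3-oxoprop-1-en-1-yl]cyclopentyl benzoate (CNP0489076.2) | CC(=O)O[C@H]([C@H](C)/C=C/C(C)(C)C(C)=O)[C@@]1(OC(C)=O)C[C@@H](C)[C@H](OC(=O)c2ccccc2)[C@@H]1/C=C(\C)C=O | target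

**Step count and risks**

Total: 21 steps. Longest linear sequence: 19 steps (1–6, 8–17, 19–21); steps 7 and 18 each make one reagent or partner.

Most likely to fail, step 10 (reductive aldol). The samarium enolate carries a leaving group (O15) β to its carbon, so E1cB opening of the dioxolane to a cyclopentenone, or simple protonation of the enolate, may compete with aldol capture; the aldehyde may also enter from the C14 face. Fallback, setting out from 15 and returning at 18: reduction of 15 with zinc dust in the presence of Me3SiCl (TMEDA, Et2O, 0 °C) silylates the enolate as it forms and should give the regiodefined trimethylsilyl enol ether F1. A Mukaiyama aldol addition of F1 to methacrolein 16 (BF3·OEt2, CH2Cl2, −78 °C), with an open transition state and attack again on the O15 face, then gives 18 after aqueous work-up.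

Step 12 (C2 methylation). The but-3-en-2-yl group lies under the ring near C1 and may compete with the C4 arm in steering the electrophile, so iodomethane may enter from both faces or mainly cis to the arm; proton transfer between enolate and product may also cause over-methylation. Fallback, setting out from 19 (through enolate 20) and returning at 21: the C2 centre is made in a C–H instead of a C–C bond-forming event, so that entry of the reagent cis to the arm becomes the productive direction. Enolate 20 is trapped with dimethyl(methylidene)ammonium iodide to give the Mannich base F2, quaternisation with MeI gives the trimethylammonium iodide F3, and NaHCO3 eliminates trimethylamine to the 2-methylidene ketone F4. Conjugate reduction of F4 with LiBH(s-Bu)3 (1.0 equiv, THF, −78 °C) forms the tetrasubstituted lithium enolate F5 regiospecifically, and kinetic protonation with the bulky donor 2,6-di-tert-butylphenol, which discriminates the faces better than iodomethane, should leave the methyl group trans to the arm in 21.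

Step 19 (cross-metathesis). Both alkenes are branched at the allylic carbon, so productive metathesis may be slower than catalyst decay, and the ruthenium carbene at C12 could instead close onto the C5=C6 alkene. Fallback, setting out from 25 and returning at 31, builds C11=C12 by aldol addition and dehydration. Hydroboration of 25 with 9-BBN-H (2.5 equiv, THF; the trisubstituted alkene is not attacked) gives the bis-boron adduct F6, and oxidation with NaBO3·4H2O gives the diol F7. Dess–Martin periodinane oxidises both primary alcohols to the dialdehyde F8. A Mukaiyama aldol addition of 2-methyl-3-(trimethylsilyloxy)but-2-ene (BF3·OEt2, CH2Cl2, −78 °C) to the more reactive saturated aldehyde C11 creates C10 and gives the β-hydroxy ketone F9. Mesylation (MsCl, Et3N) gives the methanesulfonate F10, and elimination with DBU (toluene, 80 °C), which can only run towards C12 because C10 is quaternary, should give the E alkene of 31.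

Further compounds
F1 | step 10 | trimethylsilyl enol ether (4R,5R)-4-[(2R)-but-3-en-2-yl]-2,2-dimethyl-7-(trimethylsilyloxy)-1,3-dioxaspiro[4.4]non-6-ene | O1[C@H]([C@H](C)C=C)[C@@]2(OC1(C)C)CCC(O[Si](C)(C)C)=C2
F2 | step 12 | Mannich base, the 8-[(dimethylamino)methyl] derivative of 19 (C8 epimers) | O1[C@H]([C@H](C)C=C)[C@@]2(OC1(C)C)CC(CN(C)C)C(=O)[C@@H]2[C@@H](O[Si](CC)(CC)CC)C(C)=C
F3 | step 12 | trimethylammonium iodide of F2 | O1[C@H]([C@H](C)C=C)[C@@]2(OC1(C)C)CC(C[N+](C)(C)C)C(=O)[C@@H]2[C@@H](O[Si](CC)(CC)CC)C(C)=C.[I-]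
F4 | step 12 | (4R,5R,6R)-4-[(2R)-but-3-en-2-yl]-2,2-dimethyl-8-methylidene-6-[(1R)-2-methyl-1-(triethylsilyloxy)prop-2-en-1-yl]-1,3-dioxaspiro[4.4]nonan-7-one | O1[C@H]([C@H](C)C=C)[C@@]2(OC1(C)C)CC(=C)C(=O)[C@@H]2[C@@H](O[Si](CC)(CC)CC)C(C)=C
F5 | step 12 | lithium enolate of 21 (C2(CH3)=C3–OLi) | O1[C@H]([C@H](C)C=C)[C@@]2(OC1(C)C)CC(C)=C(O[Li])[C@@H]2[C@@H](O[Si](CC)(CC)CC)C(C)=C
F6 | step 19 | bis(9-borabicyclo[3.3.1]nonan-9-yl) adduct of 25 (boron on C11 and on O7) | O1[C@H]([C@H](C)CCB3C4CCCC3CCC4)[C@@]2(OC1(C)C)C[C@@H](C)[C@H](OC(=O)c5ccccc5)[C@@H]2/C=C(\C)COB6C7CCCC6CCC7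
F7 | step 19 | (4R,5R,6S,7S,8R)-4-[(2R)-4-hydroxybutan-2-yl]-6-[(1E)-3-hydroxy-2-methylprop-1-en-1-yl]-2,2,8-trimethyl-1,3-dioxaspiro[4.4]nonan-7-yl benzoate | O1[C@H]([C@H](C)CCO)[C@@]2(OC1(C)C)C[C@@H](C)[C@H](OC(=O)c3ccccc3)[C@@H]2/C=C(\C)CO
F8 | step 19 | (4R,5R,6S,7S,8R)-2,2,8-trimethyl-6-[(1E)-2-methyl-3-oxoprop-1-en-1-yl]-4-[(2R)-4-oxobutan-2-yl]-1,3-dioxaspiro[4.4]nonan-7-yl benzoate | O1[C@H]([C@H](C)CC=O)[C@@]2(OC1(C)C)C[C@@H](C)[C@H](OC(=O)c3ccccc3)[C@@H]2/C=C(\C)C=O
F9 | step 19 | (4R,5R,6S,7S,8R)-4-[(2R)-4-hydroxy-5,5-dimethyl-6-oxoheptan-2-yl]-2,2,8-trimethyl-6-[(1E)-2-methyl-3-oxoprop-1-en-1-yl]-1,3-dioxaspiro[4.4]nonan-7-yl benzoate (C11 epimers) | O1[C@H]([C@H](C)CC(O)C(C)(C)C(C)=O)[C@@]2(OC1(C)C)C[C@@H](C)[C@H](OC(=O)c3ccccc3)[C@@H]2/C=C(\C)C=O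
F10 | step 19 | methanesulfonate of F9 at the C11 hydroxyl | O1[C@H]([C@H](C)CC(OS(C)(=O)=O)C(C)(C)C(C)=O)[C@@]2(OC1(C)C)C[C@@H](C)[C@H](OC(=O)c3ccccc3)[C@@H]2/C=C(\C)C=O
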